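**Retrosynthetic overview**
1. The quinone (C1=O, C2–OH, C3–pentadecyl, C4=O, C5–OMe, C6–H) is traced back to a 6-methoxy-2-pentadecyl-3-silyloxyphenol that already carries the chain and the oxygens at C2, C4 and C5; the last oxygen is added by oxidation of C1–H, para to the C4 phenol, followed by desilylation.
2. That phenol is assembled in one operation from a siloxyalkyne (C2, C3 and the chain) and 4-methoxyvinylketene (C4, C1, C6, C5), the ketene being made in the flask from a diazoketone by photochemical Wolff rearrangement. A [2+2] cycloaddition forms C1–C2 and C3–C4, and a 6π electrocyclization then forms C4–C5.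
3. The siloxyalkyne comes from ethyl hexadecanoate by one-carbon ynolate homologation and O-silylation; the diazoketone comes from (E)-4-methoxybut-3-en-2-one by trifluoroacetylation and diazo transfer.
4. Enabling feature: in the quinone ring C2–O and C4–O flank the alkylated C3, which at the phenol level is a 2-alkylresorcinol, the signature of an ynol ether C≡C joined to a ketene C=O. C5(OMe)=C6H is an enol ether that can be the vinyl end of that ketene, and C1 can be carried as C–H.
5. Ring order: the six-membered carbocycle is the only ring and is formed in the key step, through a transient four-membered ring.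

Key step: step 4

Remark: the target has no stereocentre; ring atoms are numbered throughout as in 2-hydroxy-5-methoxy-3-pentadecylcyclohexa-2,5-diene-1,4-dione.

**Route**

Step 1
Reactants: 1 ethyl hexadecanoate
Product: 4 triisopropyl(heptadec-1-yn-1-yloxy)silane, via lithium 1,1-dibromoheptadec-1-en-2-olate 2 (not isolated), via lithium heptadec-1-yn-1-olate 3 (not isolated)
Conditions: CH2Br2, LiTMP (lithium 2,2,6,6-tetramethylpiperidide), THF, −78 °C; LiHMDS (LiN(SiMe3)2), −78 °C; n-BuLi, −78 °C to rt; iPr3SiCl, −78 °C to rt; non-acidic work-up, filtration through basic alumina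
Reagents that add atoms: dibromomethane, BrCBr; triisopropylsilyl chloride, CC(C)[Si](Cl)(C(C)C)C(C)C
Why: Kowalski ester homologation, in which LiCHBr2 adds to the ester, the derived dibromo enolate 2 undergoes bromine–lithium exchange and carbenoid 1,2-shift of the pentadecyl group to ynolate 3, and the bulky silyl chloride should silylate 3 on oxygen to give the siloxyalkyne.

Step 2
Reactants: 5 (E)-4-methoxybut-3-en-2-one
Product: 6 (E)-1,1,1-trifluoro-6-methoxyhex-5-ene-2,4-dione
Conditions: LiHMDS (LiN(SiMe3)2), THF, −78 °C; CF3CO2CH2CF3, −78 °C; brief cold 1 M HCl work-up, crude product used at once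
Reagents that add atoms: 2,2,2-trifluoroethyl trifluoroacetate, O=C(OCC(F)(F)F)C(F)(F)F
Why: Crossed Claisen condensation, in which LiHMDS deprotonates the only enolizable position (the methyl group) of the vinylogous ester and the kinetic enolate is C-acylated by the activated trifluoroacetate, which installs the activating group for diazo transfer.

Step 3
Reactants: 6 (E)-1,1,1-trifluoro-6-methoxyhex-5-ene-2,4-dione
Product: 7 (E)-1-diazo-4-methoxybut-3-en-2-one
Conditions: MsN3, Et3N, H2O (1 equiv), MeCN, rt
Reagents that add atoms: methanesulfonyl azide, CS(=O)(=O)N=[N+]=[N-]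
Why: Regitz-type detrifluoroacetylative diazo transfer, in which the activated methylene of 6 takes the diazo group from the sulfonyl azide and the trifluoroacetyl group leaves on the sulfonamide nitrogen, a sequence that avoids diazomethane and its cycloaddition to the enone double bond.

Step 4
Reactants: 7 (E)-1-diazo-4-methoxybut-3-en-2-one; 4 triisopropyl(heptadec-1-yn-1-yloxy)silane
Product: 12 6-methoxy-2-pentadecyl-3-(triisopropylsilyloxy)phenol, via (E)-4-methoxybuta-1,3-dien-1-one 8 (not isolated), via 4-[(E)-2-methoxyethenyl]-2-pentadecyl-3-(triisopropylsilyloxy)cyclobut-2-en-1-one 9 (not isolated), via (3E,5E)-6-methoxy-2-pentadecyl-3-(triisopropylsilyloxy)hexa-1,3,5-trien-1-one 10 (not isolated), via 6-methoxy-2-pentadecyl-3-(triisopropylsilyloxy)cyclohexa-2,4-dien-1-one 11 (not isolated)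
Conditions: hν (254 nm, low-pressure mercury lamps, Vycor vessel), ClCH2CH2Cl, degassed, rt; then 80 °C
Reagents that add atoms: none
Why: Irradiation triggers a photochemical Wolff rearrangement of 7 (loss of N2 and 1,2-shift of the methoxyvinyl group from the carbonyl carbon, the future C4, to the diazo carbon, the future C1) to vinylketene 8, whose electrophilic carbonyl carbon is attacked by the chain-bearing, nucleophilic alkyne carbon (C3) in a regioselective [2+2] cycloaddition that also joins the ketene α-carbon (C1) to the oxygen-bearing alkyne carbon (C2), giving cyclobutenone 9. Four-electron electrocyclic opening of 9 (light or heat) gives dienylketene 10, whose six-electron electrocyclization joins the ketene carbon C4 to the methoxy-bearing terminus C5, and tautomerization of dienone 11 then gives phenol 12. This is the photochemical diazoketone variant of the Danheiser benzannulation, which has close precedent for vinylketenes combined with siloxyalkynes. The only ring, the six-membered carbocycle, is closed by 6π electrocyclization after a four-membered ring has been made by [2+2] cycloaddition and opened again. The sp3 ring carbons of 9 and 11 are transient, racemic stereocentres that are erased on aromatization, so no stereocentre has to be controlled. The step needs head-to-tail regiochemistry in the [2+2] event, secured by the matched polarization of ynol ether and ketene, and inward rotation of the methoxyvinyl group on ring opening, secured because the opening is reversible and only the inward isomer is drained by cyclization.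

Step 5
Reactants: 12 6-methoxy-2-pentadecyl-3-(triisopropylsilyloxy)phenol
Product: 14 2-hydroxy-5-methoxy-3-pentadecylcyclohexa-2,5-diene-1,4-dione, via 5-methoxy-3-pentadecyl-2-(triisopropylsilyloxy)cyclohexa-2,5-diene-1,4-dione 13 (not isolated)
Conditions: O2 (1 atm), Co(salen) ([N,N'-ethylenebis(salicylideneiminato)]cobalt, divalent cobalt; 10 mol %), DMF, rt; then 48% aq. HF, MeCN, 0 °C
Reagents that add atoms: dioxygen, O=O
Why: Cobalt–salen-catalysed aerobic oxidation of a 2,6-disubstituted phenol with a free para position should give the para-quinone by oxygenation of the phenoxyl radical at C1, the silyl group keeping the C2 oxygen masked so that only the C4 phenol directs, and the labile silyl vinylogous ester 13 is then cleaved by HF to the hydroxyquinone.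

**Compound list**
1 | ethyl hexadecanoate (ethyl palmitate) | CCCCCCCCCCCCCCCC(=O)OCC | starting material
2 | lithium 1,1-dibromoheptadec-1-en-2-olate | CCCCCCCCCCCCCCCC([O-])=C(Br)Br.[Li+] | intermediate
3 | lithium heptadec-1-yn-1-olate | CCCCCCCCCCCCCCCC#C[O-].[Li+] | intermediate
4 | triisopropyl(heptadec-1-yn-1-yloxy)silane | CCCCCCCCCCCCCCCC#CO[Si](C(C)C)(C(C)C)C(C)C | intermediate
5 | (E)-4-methoxybut-3-en-2-one | CO/C=C/C(C)=O | starting material
6 | (E)-1,1,1-trifluoro-6-methoxyhex-5-ene-2,4-dione (largely enolized) | CO/C=C/C(=O)CC(=O)C(F)(F)F | intermediate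
7 | (E)-1-diazo-4-methoxybut-3-en-2-one | CO/C=C/C(=O)C=[N+]=[N-] | intermediate
8 | (E)-4-methoxybuta-1,3-dien-1-one | CO/C=C/C=C=O | intermediate
9 | 4-[(E)-2-methoxyethenyl]-2-pentadecyl-3-(triisopropylsilyloxy)cyclobut-2-en-1-one (racemic) | CCCCCCCCCCCCCCCC1=C(O[Si](C(C)C)(C(C)C)C(C)C)C(/C=C/OC)C1=O | intermediate
10 | (3E,5E)-6-methoxy-2-pentadecyl-3-(triisopropylsilyloxy)hexa-1,3,5-trien-1-one (methoxyvinyl group cis to the ketene carbon) | CCCCCCCCCCCCCCCC(=C=O)/C(O[Si](C(C)C)(C(C)C)C(C)C)=C\C=C\OC | intermediate
11 | 6-methoxy-2-pentadecyl-3-(triisopropylsilyloxy)cyclohexa-2,4-dien-1-one (racemic) | CCCCCCCCCCCCCCCC1=C(O[Si](C(C)C)(C(C)C)C(C)C)C=CC(OC)C1=O | intermediate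
12 | 6-methoxy-2-pentadecyl-3-(triisopropylsilyloxy)phenol | CCCCCCCCCCCCCCCc1c(O)c(OC)ccc1O[Si](C(C)C)(C(C)C)C(C)C | intermediate
13 | 5-methoxy-3-pentadecyl-2-(triisopropylsilyloxy)cyclohexa-2,5-diene-1,4-dione | CCCCCCCCCCCCCCCC1=C(O[Si](C(C)C)(C(C)C)C(C)C)C(=O)C=C(OC)C1=O | intermediate
14 | 2-hydroxy-5-methoxy-3-pentadecylcyclohexa-2,5-diene-1,4-dione | CCCCCCCCCCCCCCCC1=C(O)C(=O)C=C(OC)C1=O | target

**Count**
Total steps: 5. Longest linear sequence: 4 steps (steps 2, 3, 4, 5); the other branch is step 1, then steps 4 and 5.

**Steps most likely to fail**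

Step 4. The light-driven cascade may stall or divert: the acyl carbene may add to the electron-rich alkyne instead of rearranging, the vinylketene may dimerize before it meets the alkyne, the siloxyalkyne may degrade under irradiation, or cyclobutenone 9 may not convert fully on heating. The fallback sets out from 1 and comes back at 14 without any annulation. Ester 1 is saponified (LiOH, THF/H2O; then HCl) to hexadecanoic acid F1. Decarboxylative radical alkylation of commercial 2,5-dihydroxy-1,4-benzoquinone (used in excess to limit double alkylation) with F1 under Jacobsen–Torssell conditions (AgNO3 cat., (NH4)2S2O8, MeCN/H2O, 70 °C) should give 2,5-dihydroxy-3-pentadecylcyclohexa-2,5-diene-1,4-dione F2. Acid-catalysed etherification (MeOH, BF3·OEt2 or cat. H2SO4) is expected to methylate the unhindered C5 hydroxyl rather than the C2 hydroxyl next to the chain, giving 14.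

Step 5. The oxidation may take the wrong course: carbon–carbon coupling of the phenoxyl radical, slow oxygenation next to the bulky silyl ether, or loss of the silyl group before oxidation, which would expose the second phenol and direct oxidation to the methoxy-bearing carbon. The fallback sets out from 12 and comes back at 14, introducing the oxygen by two-electron chemistry. Vilsmeier–Haack formylation (POCl3, DMF; aq. NaOAc) at the only activated free position, para to the hydroxyl, should give 4-hydroxy-5-methoxy-3-pentadecyl-2-(triisopropylsilyloxy)benzaldehyde F3. Dakin oxidation (H2O2, NaOH, THF/H2O) replaces the formyl group by hydroxyl to give 5-methoxy-3-pentadecyl-2-(triisopropylsilyloxy)benzene-1,4-diol F4. Exposure of F4 to air and aq. HF in MeCN oxidizes and desilylates it to 14; silyl migration between the neighbouring oxygens would be harmless, because every isomer converges on the same hydroxyquinone.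

Step 1. The ynolate may not form cleanly (incomplete bromine–lithium exchange or rearrangement), silylation may occur at carbon to give a silylketene, and the siloxyalkyne may hydrolyse on purification. The fallback sets out from 1 and comes back at 3. Ester 1 is reduced (i-Bu2AlH, toluene, −78 °C) to hexadecanal F5, which is homologated by the Ohira–Bestmann reaction (dimethyl (1-diazo-2-oxopropyl)phosphonate, K2CO3, MeOH) to heptadec-1-yne F6. The lithium acetylide of F6 (n-BuLi, THF) is oxidized with t-BuOOLi (from t-BuOOH and LiHMDS) to ynolate 3, which is silylated as in step 1 (iPr3SiOTf if the chloride is sluggish) to 4.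

**Further compounds**
F1 | step 4 | hexadecanoic acid | CCCCCCCCCCCCCCCC(=O)O
F2 | step 4 | 2,5-dihydroxy-3-pentadecylcyclohexa-2,5-diene-1,4-dione | CCCCCCCCCCCCCCCC1=C(O)C(=O)C=C(O)C1=O
F3 | step 5 | 4-hydroxy-5-methoxy-3-pentadecyl-2-(triisopropylsilyloxy)benzaldehyde | CCCCCCCCCCCCCCCc1c(O)c(OC)cc(C=O)c1O[Si](C(C)C)(C(C)C)C(C)C
F4 | step 5 | 5-methoxy-3-pentadecyl-2-(triisopropylsilyloxy)benzene-1,4-diol | CCCCCCCCCCCCCCCc1c(O)c(OC)cc(O)c1O[Si](C(C)C)(C(C)C)C(C)C
F5 | step 1 | hexadecanal | CCCCCCCCCCCCCCCC=O
F6 | step 1 | heptadec-1-yne | CCCCCCCCCCCCCCCC#C
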